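**Assumptions and labels.** The SMILES is taken as the absolute configuration; catalysts and reagents are bought and are not counted as starting materials. TBS = tert-butyl(dimethyl)silyl. Skeletal carbons are labelled C1–C11 in the order they occur in the target SMILES (methyls unnumbered): C1 CH–OAc, C2 CH2, C3 C(Me)–O, C4 O–CH, C5 CH2, C6 CHBr, C7 CMe2, C8 C(Me)–O, C9 CH, C10 CH2, C11 CH–OH. Target = 1S,3R,4S,6S,8S,9R,11R.

**Retrosynthetic overview**
1. Target 16 ⇐ 15: 6-endo bromoetherification of C8–OH onto the prenyl olefin (bromotetrahydropyran, C6) comes last.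
2. 15 ⇐ 13 ⇐ 11: acetate placed on C1 through the C1/C8 cyclic orthoacetate; prenyl by cross-metathesis; silyl groups removed.
3. 11 ⇐ 9: ring epoxidation, then opening by C4–OH at C3 closes the oxepane bridge (2-oxabicyclo[3.2.2]nonane; sets C3, C11).
4. 9 ⇐ 8 ⇐ 5: chelation-controlled allylation (C4); cis-selective ketone reduction (C1).
5. 5 ⇐ 3 + 4: organocatalytic asymmetric Mukaiyama aldol forms C8–C9 and sets C8 and C9; 3 ⇐ m-cresol (Birch). Ring order: carbocycle (from the arene) → oxepane bridge → bromotetrahydropyran.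

**Route**

Step 1
Reactants: 1 3-methylphenol
Product: 2 tert-butyl(dimethyl)(3-methylphenoxy)silane
Conditions: TBSCl, imidazole, DMF, 23 °C
Reagents that add atoms: tert-butyl(chloro)dimethylsilane, CC(C)(C)[Si](C)(C)Cl
Why: Standard O-silylation of a phenol (Corey conditions), no stereocenter.

Step 2
Reactants: 2 tert-butyl(dimethyl)(3-methylphenoxy)silane
Product: 3 tert-butyl(dimethyl)[(5-methylcyclohexa-1,4-dien-1-yl)oxy]silane
Conditions: Li, NH3(l), t-BuOH, THF, −78 to −33 °C
Reagents that add atoms: none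
Why: Birch reduction leaves the two donor-substituted carbons sp2, giving the 1,4-diene whose enol-silane double bond is C1=C9, so C9 is the only nucleophilic carbon; no stereocenter.

Step 3
Reactants: 3 silyl dienol ether; 4 1,1-dimethoxypropan-2-one
Product: 5 (6S)-6-[(2S)-2-(TBS-oxy)-1,1-dimethoxypropan-2-yl]-3-methylcyclohex-3-en-1-one
Conditions: (S,S)-IDPi (confined BINOL-derived imidodiphosphorimidate, 1 mol%), 4 (1.2 equiv), toluene, −78 °C
Reagents that add atoms: none
Why: Proposed new method: the chiral acid is silylated by 3 to a silylium Lewis acid paired with the confined chiral anion, which activates the electron-poor ketone carbonyl of 4; the enol silane attacks C8 through an open antiperiplanar transition state that puts the CH(OMe)2 group in the sector next to C9–H and the methyl next to C10 (8,9-syn), the anion pocket selects the enantiomeric face pair (8S,9S; the catalyst antipode is used if the sense proves opposite), and TBS is transferred to the new tertiary alkoxide; the closest known reactions are IDPi-catalysed Mukaiyama aldols of silyl ketene acetals with simple ketones and disulfonimide-catalysed Mukaiyama aldols, neither shown for a ketone-derived dienol silane or an α-ketoacetal.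

Step 4
Reactants: 5 aldol adduct
Product: 7 tert-butyl({(1S,6R)-6-[(2S)-2-(TBS-oxy)-1,1-dimethoxypropan-2-yl]-3-methylcyclohex-3-en-1-yl}oxy)dimethylsilane, via lithium alkoxide 6 (not isolated)
Conditions: L-Selectride, THF, −78 °C; then TBSOTf, −78 to 0 °C
Reagents that add atoms: tert-butyl(dimethyl)silyl triflate, CC(C)(C)[Si](C)(C)OS(=O)(=O)C(F)(F)F
Why: The bulky hydride attacks equatorially, anti to the pseudo-equatorial C9 substituent, giving the axial C1–O cis to C9–C8 (1S), and the alkoxide is O-silylated in the same flask so that C1–O is a non-participating silyl ether.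

Step 5
Reactants: 7 bis-silyl ether acetal
Product: 8 (2S)-2-(TBS-oxy)-2-[(1R,6S)-6-(TBS-oxy)-4-methylcyclohex-3-en-1-yl]propanal
Conditions: TESOTf, 2,4,6-collidine, CH2Cl2, 0 °C; then H2O
Reagents that add atoms: water, O
Why: Fujioka acetal cleavage (collidinium salt, then hydrolysis) unmasks the aldehyde without touching the TBS ethers or the ring olefin; C8 is quaternary and cannot epimerise.

Step 6
Reactants: 8 aldehyde
Product: 9 (2S,3S)-2-(TBS-oxy)-2-[(1R,6S)-6-(TBS-oxy)-4-methylcyclohex-3-en-1-yl]hex-5-en-3-ol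
Conditions: allylSnBu3, Me2AlCl (2.5 equiv), CH2Cl2, −78 °C
Reagents that add atoms: allyltributylstannane, C=CC[Sn](CCCC)(CCCC)CCCC
Why: Cram-chelate allylation: dimethylaluminium bridges the aldehyde oxygen and the C8 silyloxy oxygen (Evans-type chelation of silyl ethers) and the allylstannane adds from the methyl side of the chelate, setting C4 (S).

Step 7
Reactants: 9 homoallylic alcohol
Product: 11 (1R,3S,4S,5R,6S,8R)-4,6-bis(TBS-oxy)-1,4-dimethyl-3-(prop-2-en-1-yl)-2-oxabicyclo[3.2.2]nonan-8-ol, via epoxide 10 (not isolated)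
Conditions: mCPBA, CH2Cl2, −20 °C; then CSA (0.2 equiv), −20 to 0 °C
Reagents that add atoms: 3-chloroperoxybenzoic acid, OOC(=O)c1cccc(Cl)c1
Why: Prilezhaev epoxidation takes the trisubstituted ring olefin (not the vinyl group) on the face anti to the axial C1–OTBS and the C9 substituent, and acid-catalysed anti, Markovnikov (methyl-directed 7-endo) opening by C4–OH at tertiary C3 closes the oxepane bridge, setting C3 (R) and the trans C11–OH (R), while the silyl ethers at C1 and C8 cannot act as neighbouring groups.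

Step 8
Reactants: 11 bridged allyl compound
Product: 12 (1R,3S,4S,5R,6S,8R)-4,6-bis(TBS-oxy)-1,4-dimethyl-3-(3-methylbut-2-en-1-yl)-2-oxabicyclo[3.2.2]nonan-8-ol
Conditions: Grubbs II (5 mol%), 2-methyl-2-butene/CH2Cl2, 40 °C
Reagents that add atoms: 2-methyl-2-butene, CC=C(C)C
Why: Olefin cross-metathesis of the terminal vinyl group with excess 2-methyl-2-butene gives the prenyl group; no stereocenter is affected.

Step 9
Reactants: 12 bis-silyl ether
Product: 13 (1R,3S,4S,5R,6S,8R)-1,4-dimethyl-3-(3-methylbut-2-en-1-yl)-2-oxabicyclo[3.2.2]nonane-4,6,8-triol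
Conditions: TBAF, THF, 50 °C
Reagents that add atoms: none
Why: Fluoride desilylation frees the C1 and C8 hydroxyls; no base-sensitive group is present.

Step 10
Reactants: 13 triol
Product: 15 (1R,3S,4S,5R,6S,8R)-4,8-dihydroxy-1,4-dimethyl-3-(3-methylbut-2-en-1-yl)-2-oxabicyclo[3.2.2]nonan-6-yl acetate, via cyclic orthoacetate 14 (not isolated)
Conditions: MeC(OMe)3 (1.5 equiv), PPTS (cat.), CH2Cl2, 23 °C; then AcOH/H2O 4:1, 23 °C
Reagents that add atoms: trimethyl orthoacetate, CC(OC)(OC)OC; water, O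
Why: Only the syn-1,3-diol C1–OH/C8–OH can form a six-membered cyclic orthoacetate, and its mild hydrolysis (orthoester-mediated regioselective monoacylation) gives the hydroxy acetate, which settles on the secondary C1 oxygen by 1,3-acyl migration and leaves C8–OH and the remote C11–OH free.

Step 11
Reactants: 15 hydroxy acetate
Product: 16 target acetate (1S,3R,4S,6S,8S,9R,11R)
Conditions: TBCO (1.2 equiv), CH2Cl2, 0 °C
Reagents that add atoms: 2,4,4,6-tetrabromocyclohexa-2,5-dien-1-one, O=C1C(Br)=CC(Br)(Br)C=C1Br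
Why: Biomimetic bromoetherification: the bromonium ion of the prenyl olefin is opened 6-endo at tertiary C7 by C8–OH through a chair transition state with bromine equatorial and the bulky C9 substituent equatorial on C8, setting C6 (S).

**Compound list**
1 | 3-methylphenol (m-cresol) | Cc1cccc(O)c1 | starting material
2 | tert-butyl(dimethyl)(3-methylphenoxy)silane | Cc1cccc(O[Si](C)(C)C(C)(C)C)c1 | intermediate
3 | tert-butyl(dimethyl)[(5-methylcyclohexa-1,4-dien-1-yl)oxy]silane | CC1=CCC=C(O[Si](C)(C)C(C)(C)C)C1 | intermediate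
4 | 1,1-dimethoxypropan-2-one | CC(=O)C(OC)OC | starting material
5 | (6S)-6-[(2S)-2-(TBS-oxy)-1,1-dimethoxypropan-2-yl]-3-methylcyclohex-3-en-1-one | CC1=CC[C@@H]([C@](C)(O[Si](C)(C)C(C)(C)C)C(OC)OC)C(=O)C1 | intermediate
6 | lithium (1S,6R)-6-[(2S)-2-(TBS-oxy)-1,1-dimethoxypropan-2-yl]-3-methylcyclohex-3-en-1-olate | CC1=CC[C@@H]([C@](C)(O[Si](C)(C)C(C)(C)C)C(OC)OC)[C@@H]([O-])C1.[Li+] | intermediate
7 | tert-butyl({(1S,6R)-6-[(2S)-2-(TBS-oxy)-1,1-dimethoxypropan-2-yl]-3-methylcyclohex-3-en-1-yl}oxy)dimethylsilane | CC1=CC[C@@H]([C@](C)(O[Si](C)(C)C(C)(C)C)C(OC)OC)[C@@H](O[Si](C)(C)C(C)(C)C)C1 | intermediate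
8 | (2S)-2-(TBS-oxy)-2-[(1R,6S)-6-(TBS-oxy)-4-methylcyclohex-3-en-1-yl]propanal | CC1=CC[C@@H]([C@](C)(O[Si](C)(C)C(C)(C)C)C=O)[C@@H](O[Si](C)(C)C(C)(C)C)C1 | intermediate
9 | (2S,3S)-2-(TBS-oxy)-2-[(1R,6S)-6-(TBS-oxy)-4-methylcyclohex-3-en-1-yl]hex-5-en-3-ol | CC1=CC[C@@H]([C@](C)(O[Si](C)(C)C(C)(C)C)[C@@H](O)CC=C)[C@@H](O[Si](C)(C)C(C)(C)C)C1 | intermediate
10 | C3,C11-epoxide of 9 on the ring face opposite to C8 and the C1 silyloxy group (C3 S, C11 R; other centres as in 9) | CC(C)(C)[Si](C)(C)O[C@H]1C[C@]2(C)O[C@@H]2C[C@H]1[C@](C)(O[Si](C)(C)C(C)(C)C)[C@@H](O)CC=C | intermediate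
11 | (1R,3S,4S,5R,6S,8R)-4,6-bis(TBS-oxy)-1,4-dimethyl-3-(prop-2-en-1-yl)-2-oxabicyclo[3.2.2]nonan-8-ol | CC(C)(C)[Si](C)(C)O[C@H]1C[C@@]2(C)O[C@@H](CC=C)[C@@](C)(O[Si](C)(C)C(C)(C)C)[C@@H]1C[C@H]2O | intermediate
12 | (1R,3S,4S,5R,6S,8R)-4,6-bis(TBS-oxy)-1,4-dimethyl-3-(3-methylbut-2-en-1-yl)-2-oxabicyclo[3.2.2]nonan-8-ol | CC(C)(C)[Si](C)(C)O[C@H]1C[C@@]2(C)O[C@@H](CC=C(C)C)[C@@](C)(O[Si](C)(C)C(C)(C)C)[C@@H]1C[C@H]2O | intermediate
13 | (1R,3S,4S,5R,6S,8R)-1,4-dimethyl-3-(3-methylbut-2-en-1-yl)-2-oxabicyclo[3.2.2]nonane-4,6,8-triol | O[C@H]1C[C@@]2(C)O[C@@H](CC=C(C)C)[C@@](C)(O)[C@@H]1C[C@H]2O | intermediate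
14 | cyclic methyl orthoacetate of 13 bridging the C1 and C8 oxygens (2-methoxy-2-methyl-1,3-dioxane ring; orthoester carbon as a mixture) | COC3(C)O[C@H]1C[C@@]2(C)O[C@@H](CC=C(C)C)[C@@](C)(O3)[C@@H]1C[C@H]2O | intermediate
15 | (1R,3S,4S,5R,6S,8R)-4,8-dihydroxy-1,4-dimethyl-3-(3-methylbut-2-en-1-yl)-2-oxabicyclo[3.2.2]nonan-6-yl acetate | CC(=O)O[C@H]1C[C@@]2(C)O[C@@H](CC=C(C)C)[C@@](C)(O)[C@@H]1C[C@H]2O | intermediate
16 | CNP0247588.2: acetate 15 with the C8 oxygen closed onto C7 as a 6-bromo-7,7-dimethyltetrahydropyran cis-fused at C4–C8 (1S,3R,4S,6S,8S,9R,11R) | CC(=O)O[C@H]1C[C@@]2(C)O[C@H]3C[C@H](Br)C(C)(C)O[C@@]3(C)[C@@H]1C[C@H]2O | target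

**Step count and risks**

Total steps: 11. Longest linear sequence: 11 (1 → 16; 4 is bought).

The three steps most likely to fail:

Step 3 (the proposed new aldol). A ketone-derived dienol silane is far less nucleophilic than the silyl ketene acetals used so far with these catalysts. The silylium catalyst may ionise the acetal of 4 instead of activating its ketone. The enantio- and diastereoselectivity are untested. The fallback uses known chemistry; it sets out from 3 and comes back at 8. A Cu(II)–tBu-box-catalysed Mukaiyama aldol of 3 with methyl pyruvate (CC(=O)C(=O)OC), which is syn-selective for substituted enol silanes, gives methyl (2S)-2-(TBS-oxy)-2-[(1S)-4-methyl-6-oxocyclohex-3-en-1-yl]propanoate F1. L-Selectride at −78 °C followed at once by TBSOTf, to trap the alkoxide before it lactonises onto the ester, gives methyl (2S)-2-(TBS-oxy)-2-[(1R,6S)-6-(TBS-oxy)-4-methylcyclohex-3-en-1-yl]propanoate F2. DIBAL-H at −78 °C reduces the α-silyloxy ester to aldehyde 8.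

Step 6. Chelation through a hindered tertiary silyl ether may be too weak, in which case Felkin–Anh addition gives the C4 epimer. The fallback sets C4 by hydride instead of by C–C bond formation; it sets out from 8 and comes back at 9. Allylmagnesium bromide adds without chelation to give mainly (2S,3R)-2-(TBS-oxy)-2-[(1R,6S)-6-(TBS-oxy)-4-methylcyclohex-3-en-1-yl]hex-5-en-3-ol F3 together with some 9. Dess–Martin oxidation of the mixture gives (2S)-2-(TBS-oxy)-2-[(1R,6S)-6-(TBS-oxy)-4-methylcyclohex-3-en-1-yl]hex-5-en-3-one F4. L-Selectride at −78 °C attacks anti to the C8–OTBS bond (Felkin–Anh), which is the matched sense, and returns 9.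

Step 7. The C4 hydroxyl can also attack C11 (the stereoelectronically easier 6-exo mode, giving a 2-oxabicyclo[3.3.1]nonane), and the tertiary cation can undergo Meinwald rearrangement. The fallback makes C3 the only electrophilic carbon; it sets out from epoxide 10 (isolated after a NaHCO3-buffered epoxidation) and comes back at 11. Diethylaluminium 2,2,6,6-tetramethylpiperidide isomerises the epoxide to the exocyclic allylic alcohol (2S,3S)-2-(TBS-oxy)-2-[(1R,2S,5R)-2-(TBS-oxy)-5-hydroxy-4-methylidenecyclohexyl]hex-5-en-3-ol F5, with C11–OH already in place. Hg(OCOCF3)2 then effects intramolecular Markovnikov alkoxymercuration by C4–OH at C3, giving the bridged organomercurial F6 (11 with CH2HgOCOCF3 in place of the C3 methyl). Alkaline NaBH4 demercuration gives 11.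

Further compounds
F1 | step 3 | methyl (2S)-2-(TBS-oxy)-2-[(1S)-4-methyl-6-oxocyclohex-3-en-1-yl]propanoate | CC1=CC[C@@H]([C@](C)(O[Si](C)(C)C(C)(C)C)C(=O)OC)C(=O)C1
F2 | step 3 | methyl (2S)-2-(TBS-oxy)-2-[(1R,6S)-6-(TBS-oxy)-4-methylcyclohex-3-en-1-yl]propanoate | CC1=CC[C@@H]([C@](C)(O[Si](C)(C)C(C)(C)C)C(=O)OC)[C@@H](O[Si](C)(C)C(C)(C)C)C1
F3 | step 6 | (2S,3R)-2-(TBS-oxy)-2-[(1R,6S)-6-(TBS-oxy)-4-methylcyclohex-3-en-1-yl]hex-5-en-3-ol | CC1=CC[C@@H]([C@](C)(O[Si](C)(C)C(C)(C)C)[C@H](O)CC=C)[C@@H](O[Si](C)(C)C(C)(C)C)C1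
F4 | step 6 | (2S)-2-(TBS-oxy)-2-[(1R,6S)-6-(TBS-oxy)-4-methylcyclohex-3-en-1-yl]hex-5-en-3-one | CC1=CC[C@@H]([C@](C)(O[Si](C)(C)C(C)(C)C)C(=O)CC=C)[C@@H](O[Si](C)(C)C(C)(C)C)C1
F5 | step 7 | (2S,3S)-2-(TBS-oxy)-2-[(1R,2S,5R)-2-(TBS-oxy)-5-hydroxy-4-methylidenecyclohexyl]hex-5-en-3-ol | C=C1C[C@H](O[Si](C)(C)C(C)(C)C)[C@H]([C@](C)(O[Si](C)(C)C(C)(C)C)[C@@H](O)CC=C)C[C@H]1O
F6 | step 7 | bridged organomercurial: 11 bearing CH2–Hg–OCOCF3 in place of the C3 methyl group | CC(C)(C)[Si](C)(C)O[C@H]1C[C@@]2(C[Hg]OC(=O)C(F)(F)F)O[C@@H](CC=C)[C@@](C)(O[Si](C)(C)C(C)(C)C)[C@@H]1C[C@H]2O
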